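The late readings are where your hunch looked, and they are a good place to start. At 4.00 min the feed has delivered 80.0% of the charge of the monomer X, and X still stands at 77.7% in the theta run and 73.7% in the epsilon run. So in these two runs X stays near the feed line, and for this flask I reckon with X as fed.

| flask | X | E | J | remark | time |
|---|---|---|---|---|---|
| theta | 16 mM (fed, over 5.0 min) | 0.16 mM | 38 µM | run made earlier |  |
| epsilon | 16 mM (fed, over 5.0 min) | 0.16 mM | 84 µM | run made earlier |  |
| delta | 16 mM (fed, over 5.0 min) | 0.32 mM | 56 µM | run made earlier |  |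
| flask | 16 mM (fed, over 5.0 min) | 0.160 mM | 56 µM |  | 5.0 min |

| run | time / min | Q / % | X / % | L / % |
|---|---|---|---|---|
| theta | 0.200 | 0 | 4.4 | 0.3 |
| theta | 0.667 | 0 | 13.3 | 0 |
| theta | 1.00 | 0.2 | 19.9 | 0.7 |
| theta | 1.50 | 0 | 30.0 | 0 |
| theta | 2.50 | 0.7 | 49.0 | 0.8 |
| theta | 3.00 | 0.7 | 59.1 | 0.5 |
| theta | 4.00 | 1.5 | 77.7 | 1.3 |
| epsilon | 0.333 | 0 | 6.4 | 0 |
| epsilon | 0.500 | 0 | 10.4 | 0 |
| epsilon | 0.667 | 0 | 13.4 | 0 |
| epsilon | 1.00 | 0.2 | 20.2 | 0 |
| epsilon | 1.50 | 0.6 | 29.6 | 0.5 |
| epsilon | 2.50 | 1.2 | 49.1 | 0 |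
| epsilon | 4.00 | 3.4 | 73.7 | 2.3 |
| delta | 0.333 | 0 | 7.2 | 0 |
| delta | 1.00 | 0.3 | 19.5 | 0.4 |
| delta | 2.00 | 0.5 | 40.4 | 0 |
| delta | 3.00 | 1.2 | 59.3 | 1.0 |
| delta | 4.00 | 0.5 | 77.0 | 1.6 |

(each reading ± 0.5 percentage points)

- percentages count the whole charge, also what has not yet gone in

- how much Q the flask holds at 5.0 min, in percent of the X charged
- how much X the flask holds at 5.0 min, in percent of the X charged
- how much L the flask holds at 5.0 min, in percent of the X charged
- concentration of G at 5.0 min, in mM

For your quick number, work with the fraction of the initiator J left, not with the living ends G made. I assume that J goes by meeting X, which makes its loss pseudo-first-order: the logarithm of the fraction left falls in step with the area under the X curve. Call that area the exposure A. A steady feed draws a triangle, so for this flask A is 2.40 M·s at 5.0 min. The fraction of J left is then exp(-kA), with k the constant of that step. J is not among the readings, and I commit to no figure for k. If each J gives one G, the J spent is the ceiling on G, and that J is less than the 56 µM charged.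

The forecast says Q 4.2%, X 93%, L 2.9% and G 0.035 mM, adding of G that “this is poorly constrained”.

The flask gives Q 3.15%, X 93.3%, L 3.49% and G 0.0181 mM, so the forecast's G stands higher.

    2 X → Z (k = 1.50 × 10⁻⁴ /M/s)
    X + G → Q + G, rate k2*[G]*[X] (k = 28.0 /M/s)
    G + E → D (k = 58.0 /M/s)
    Q → L (k = 0.0110 /s)
    X + J → G + Q (k = 0.850 /M/s)

With the constant of X + J, the exposure 2.40 M·s leaves 13.0% of J, and the flask holds 14.0%. Of the 0.0482 mM of J gone, G holds 0.0181 mM and D, the form made from G and E, holds 0.0300 mM. In the neighbour flask, charged with 4.0 mM of X, the exposure falls to 0.600 M·s, a quarter of the first flask's, which leaves 60.0% of J. That flask holds 60.6% of J and 0.00997 mM of G.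

The data were generated by integration for substances that don't exist; scatter was added.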